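**Plan**
1. Flavone numbering is used (O1, C2–C4, C4a, C5–C8, C8a; ring B primed). The retrosynthesis first masks 5-OH and 3'-OH as MOM ethers. It then cuts three bonds of ring C at once: C4a–C4, C4–C3 and O1–C2.
2. Enabling feature: C4 carries only the carbonyl oxygen and is bonded to ring A at C4a and to the two-carbon C3=C2 link. O1 hangs on C8a, the ring-A carbon next to C4a. An ortho-iodophenol plus CO supplies this adjacent C–C(=O)/C–O pair, and C3=C2 with ring B is a terminal arylacetylene.
3. Rings A and B share a 3-oxy-4,5-dimethoxy pattern, so both fragments come from 3-hydroxy-4,5-dimethoxybenzaldehyde. Its formyl carbon becomes C2 in the ring B fragment. In the ring A fragment it is exchanged for the C5 oxygen.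
4. Forward order: the alkyne takes 2 steps and the iodophenol 5 steps (carbamate on the future O1, Baeyer–Villiger oxidation, MOM on O5, carbamate-directed iodination at C4a, hydrolysis). Rings A and B are carried in intact, and ring C is the only ring formed (step 8). O5 is kept as an acetal so that the last step need not distinguish between methoxy groups.
5. Stereochemistry: the target has no stereocentre and no configurable double bond, so nothing has to be set or preserved.

Key step: step 8

Remark: the molecule is achiral, so "single enantiomer" is taken to mean the one constitution written in the target SMILES.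

**Step 1**
Reactants: 1 3-hydroxy-4,5-dimethoxybenzaldehyde
Product: 2 3,4-dimethoxy-5-(methoxymethoxy)benzaldehyde
Conditions: MOMCl, i-Pr2NEt, CH2Cl2, 0 °C → rt
Reagents that add atoms: chloromethyl methyl ether (MOMCl), COCCl
Why: O-alkylation of the only phenol with a highly reactive chloromethyl ether (MOM acetal formation), under a hindered amine base that leaves the aldehyde and the methyl ethers untouched.

**Step 2**
Reactants: 2 3,4-dimethoxy-5-(methoxymethoxy)benzaldehyde; 3 dimethyl (1-diazo-2-oxopropyl)phosphonate
Product: 4 5-ethynyl-1,2-dimethoxy-3-(methoxymethoxy)benzene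
Conditions: K2CO3, MeOH, rt
Reagents that add atoms: dimethyl (1-diazo-2-oxopropyl)phosphonate (3), COP(=O)(OC)C(=[N+]=[N-])C(C)=O
Why: Seyferth–Gilbert homologation in its Ohira–Bestmann form, in which methanolysis of 3 frees the diazomethylphosphonate anion, this olefinates the non-enolisable aryl aldehyde, and loss of N2 with a 1,2-hydride shift gives the terminal alkyne under mild base that does not harm the acetal.

**Step 3**
Reactants: 1 3-hydroxy-4,5-dimethoxybenzaldehyde
Product: 5 5-formyl-2,3-dimethoxyphenyl N,N-diethylcarbamate
Conditions: ClC(O)NEt2, K2CO3, MeCN, reflux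
Reagents that add atoms: diethylcarbamoyl chloride, CCN(CC)C(Cl)=O
Why: O-carbamoylation of the phenoxide (nucleophilic acyl substitution) protects the future O1 and installs the strongest oxygen-based directing group for the later metalation.

**Step 4**
Reactants: 5 5-formyl-2,3-dimethoxyphenyl N,N-diethylcarbamate
Product: 7 5-hydroxy-2,3-dimethoxyphenyl N,N-diethylcarbamate, via aryl formate 6 (not isolated)
Conditions: mCPBA, CH2Cl2, 0 °C → rt; then K2CO3 (cat.), MeOH, rt
Reagents that add atoms: mCPBA, OOC(=O)c1cccc(Cl)c1
Why: Baeyer–Villiger oxidation of an electron-rich benzaldehyde, in which the aryl group with its para-methoxy substituent migrates in preference to hydride, and the labile formate 6 is then transesterified under conditions far too mild to touch the diethylcarbamate.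

**Step 5**
Reactants: 7 5-hydroxy-2,3-dimethoxyphenyl N,N-diethylcarbamate
Product: 8 2,3-dimethoxy-5-(methoxymethoxy)phenyl N,N-diethylcarbamate
Conditions: MOMCl, i-Pr2NEt, CH2Cl2, 0 °C → rt
Reagents that add atoms: chloromethyl methyl ether (MOMCl), COCCl
Why: MOM acetal formation by O-alkylation of the single free phenol (the future 5-OH) gives a group that is stable to organolithium, hydroxide and amine and that reinforces the directing effect in the next step.

**Step 6**
Reactants: 8 2,3-dimethoxy-5-(methoxymethoxy)phenyl N,N-diethylcarbamate
Product: 10 2-iodo-5,6-dimethoxy-3-(methoxymethoxy)phenyl N,N-diethylcarbamate, via aryllithium 9 (not isolated)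
Conditions: s-BuLi, TMEDA, THF, −78 °C; then I2, THF, −78 °C → rt
Reagents that add atoms: iodine, II
Why: Directed ortho-metalation followed by iodinolysis, in which the only C–H ortho to the carbamate lies between it and the MOM ether (the two best directing groups on the ring) and should be deprotonated ahead of the C–H between OMe and OMOM, while holding −78 °C suppresses the anionic ortho-Fries shift.

**Step 7**
Reactants: 10 2-iodo-5,6-dimethoxy-3-(methoxymethoxy)phenyl N,N-diethylcarbamate
Product: 11 2-iodo-5,6-dimethoxy-3-(methoxymethoxy)phenol
Conditions: NaOH, EtOH–H2O, reflux, Ar; then aq NH4Cl, 0 °C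
Reagents that add atoms: none
Why: Alkaline hydrolysis (acyl–oxygen cleavage) of an aryl N,N-dialkylcarbamate is the standard release after directed metalation, and the acetal, the methyl ethers and the aryl iodide tolerate hydroxide while the near-neutral work-up spares the MOM group.

**Step 8**
Reactants: 11 2-iodo-5,6-dimethoxy-3-(methoxymethoxy)phenol; 12 carbon monoxide; 4 5-ethynyl-1,2-dimethoxy-3-(methoxymethoxy)benzene
Product: 15 5,3'-bis(methoxymethoxy)-7,8,4',5'-tetramethoxyflavone, via hydroxyaryl ynone 13 (not isolated), via enaminone 14 (not isolated)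
Conditions: PdCl2(dppf) (5 mol %), CO (20 bar), Et2NH, 120 °C, autoclave, no copper
Reagents that add atoms: carbon monoxide (12), [C-]#[O+]
Why: Oxidative addition of Pd(0) to the C–I bond of 11 (future C4a) is followed by migratory insertion of CO to an aroylpalladium iodide, which takes up the amine-deprotonated alkyne 4 and reductively eliminates ynone 13, creating C4a–C4 and C4–C3. Diethylamine then adds to the β-carbon (C2) to give the push–pull enaminone 14, and the C8a hydroxyl closes ring C by 6-endo-trig attack at C2 with expulsion of the amine, creating O1–C2. The closest known reaction type is the palladium-catalysed carbonylative Sonogashira coupling and annulation of 2-iodophenols with terminal arylacetylenes in a secondary amine, an established flavone synthesis. No stereocentre is formed. Two selectivities are needed: CO insertion must precede alkyne transfer, which is favoured by CO pressure, the absence of copper and the fast insertion of an electron-rich aryl–Pd bond, and 6-endo closure must win over 5-exo closure, which the enaminone secures because C2 is its only electrophilic carbon. Only the C8a oxygen is free, the C5 oxygen being an acetal, so closure cannot take place through the other ortho oxygen.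

**Step 9**
Reactants: 15 5,3'-bis(methoxymethoxy)-7,8,4',5'-tetramethoxyflavone
Product: 16 5,3'-dihydroxy-7,8,4',5'-tetramethoxyflavone
Conditions: HCl (1.25 M in MeOH), THF, 40 °C
Reagents that add atoms: none
Why: Acid-catalysed transacetalisation of both aryl MOM ethers with methanol should leave the four methyl ethers and the chromone intact, since these conditions are far milder than those that cause Wessely–Moser isomerisation of 5,7,8-oxygenated flavones.

**Compound list**
1 | 3-hydroxy-4,5-dimethoxybenzaldehyde | O=Cc1cc(O)c(OC)c(OC)c1 | starting material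
2 | 3,4-dimethoxy-5-(methoxymethoxy)benzaldehyde | O=Cc1cc(OCOC)c(OC)c(OC)c1 | intermediate
3 | dimethyl (1-diazo-2-oxopropyl)phosphonate | COP(=O)(OC)C(=[N+]=[N-])C(C)=O | starting material
4 | 5-ethynyl-1,2-dimethoxy-3-(methoxymethoxy)benzene | C#Cc1cc(OC)c(OC)c(OCOC)c1 | intermediate
5 | 5-formyl-2,3-dimethoxyphenyl N,N-diethylcarbamate | CCN(CC)C(=O)Oc1cc(C=O)cc(OC)c1OC | intermediate
6 | 5-(formyloxy)-2,3-dimethoxyphenyl N,N-diethylcarbamate (not isolated) | CCN(CC)C(=O)Oc1cc(OC=O)cc(OC)c1OC | intermediate
7 | 5-hydroxy-2,3-dimethoxyphenyl N,N-diethylcarbamate | CCN(CC)C(=O)Oc1cc(O)cc(OC)c1OC | intermediate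
8 | 2,3-dimethoxy-5-(methoxymethoxy)phenyl N,N-diethylcarbamate | CCN(CC)C(=O)Oc1cc(OCOC)cc(OC)c1OC | intermediate
9 | [2-(diethylcarbamoyloxy)-3,4-dimethoxy-6-(methoxymethoxy)phenyl]lithium (not isolated) | [Li]c1c(OCOC)cc(OC)c(OC)c1OC(=O)N(CC)CC | intermediate
10 | 2-iodo-5,6-dimethoxy-3-(methoxymethoxy)phenyl N,N-diethylcarbamate | CCN(CC)C(=O)Oc1c(I)c(OCOC)cc(OC)c1OC | intermediate
11 | 2-iodo-5,6-dimethoxy-3-(methoxymethoxy)phenol | Oc1c(I)c(OCOC)cc(OC)c1OC | intermediate
12 | carbon monoxide | [C-]#[O+] | starting material
13 | 1-[2-hydroxy-3,4-dimethoxy-6-(methoxymethoxy)phenyl]-3-[3,4-dimethoxy-5-(methoxymethoxy)phenyl]prop-2-yn-1-one (not isolated) | O=C(C#Cc1cc(OC)c(OC)c(OCOC)c1)c1c(O)c(OC)c(OC)cc1OCOC | intermediate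
14 | 3-(diethylamino)-1-[2-hydroxy-3,4-dimethoxy-6-(methoxymethoxy)phenyl]-3-[3,4-dimethoxy-5-(methoxymethoxy)phenyl]prop-2-en-1-one (not isolated; push–pull alkene, geometry labile and not assigned) | CCN(CC)C(=CC(=O)c1c(O)c(OC)c(OC)cc1OCOC)c1cc(OC)c(OC)c(OCOC)c1 | intermediate
15 | 5,3'-bis(methoxymethoxy)-7,8,4',5'-tetramethoxyflavone | COCOc1cc(-c2cc(=O)c3c(OCOC)cc(OC)c(OC)c3o2)cc(OC)c1OC | intermediate
16 | 5,3'-dihydroxy-7,8,4',5'-tetramethoxyflavone (achiral) | COc1cc(-c2cc(=O)c3c(O)cc(OC)c(OC)c3o2)cc(O)c1OC | target

**Totals**
Total step count: 9.
Longest linear sequence: 7 (steps 3–9, from 1).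

**Steps most likely to fail**

1. Step 8.
   - Risk: oxidative addition at a C–I bond flanked by two oxygen substituents on a very electron-rich ring may be slow. Alkyne transfer may outrun CO insertion. The solvent amine may intercept the acylpalladium species.
   - Fallback: it sets out from 4 and 11, returns at 13, and takes C4 from an acylating agent instead of the gas. Alkyne 4 is deprotonated (n-BuLi, THF, −78 °C) and quenched with N-methoxy-N-methylcarbamoyl chloride. This gives the alkynyl Weinreb amide N-methoxy-N-methyl-3-[3,4-dimethoxy-5-(methoxymethoxy)phenyl]prop-2-ynamide F1. Iodophenol 11 is treated with n-BuLi (2.2 equiv, THF, −78 °C), so that O–H deprotonation and iodine–lithium exchange give the O,C-dilithiated arene F2. Acylation of F2 by F1 should deliver ynone 13, now isolated. Warming 13 in Et2NH–EtOH carries it through 14 to 15.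

2. Step 6.
   - Risk: deprotonation may be shared with the C–H between the methoxy and MOM groups. Migration of the carbamoyl group from oxygen to the lithiated carbon may begin before the iodine quench.
   - Fallback: it sets out from 8 and 4, returns at 13, and fixes the regiochemistry through the phenol itself. Carbamate 8 is hydrolysed first (NaOH, EtOH–H2O, reflux) to 2,3-dimethoxy-5-(methoxymethoxy)phenol F3. Its single free ortho position is formylated under magnesium phenoxide control (MgCl2, Et3N, paraformaldehyde, MeCN, reflux; Casnati–Skattebøl formylation) to give 2-hydroxy-3,4-dimethoxy-6-(methoxymethoxy)benzaldehyde F4. With its phenol deprotonated beforehand by NaH, F4 takes up the lithium acetylide of 4 (THF, −78 → 0 °C) to give the racemic propargylic alcohol F5. MnO2 in CH2Cl2 oxidises F5 to ynone 13, which Et2NH closes through 14 to 15. This detour gives up the iodide and carbon monoxide, and it would be used only if 10 cannot be obtained as a single isomer.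

3. Step 7.
   - Risk: attack of hydroxide on a carbamate carbonyl shielded on both sides by iodine and methoxy may be very slow. Prolonged heating could then bring loss of iodine or air oxidation of the electron-rich phenoxide.
   - Fallback: it sets out from 10 and returns at 11, replacing acyl substitution by reduction. Schwartz reagent (Cp2Zr(H)Cl, THF, rt) hydrozirconates the carbamate carbonyl, and the adduct collapses to the zirconium phenoxide, which is hydrolysed on work-up. This is a known mild cleavage of aryl O-carbamates that tolerates aryl halides and acetals. No new compound arises.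

**Further compounds**
F1 | step 8 | N-methoxy-N-methyl-3-[3,4-dimethoxy-5-(methoxymethoxy)phenyl]prop-2-ynamide | CON(C)C(=O)C#Cc1cc(OC)c(OC)c(OCOC)c1
F2 | step 8 | lithium 2-lithio-5,6-dimethoxy-3-(methoxymethoxy)phenoxide | [Li]Oc1c([Li])c(OCOC)cc(OC)c1OC
F3 | step 6 | 2,3-dimethoxy-5-(methoxymethoxy)phenol | Oc1cc(OCOC)cc(OC)c1OC
F4 | step 6 | 2-hydroxy-3,4-dimethoxy-6-(methoxymethoxy)benzaldehyde | O=Cc1c(O)c(OC)c(OC)cc1OCOC
F5 | step 6 | rac-2-{1-hydroxy-3-[3,4-dimethoxy-5-(methoxymethoxy)phenyl]prop-2-yn-1-yl}-5,6-dimethoxy-3-(methoxymethoxy)phenol (racemate) | OC(C#Cc1cc(OC)c(OC)c(OCOC)c1)c1c(O)c(OC)c(OC)cc1OCOC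
F0 | step 7 | none | none
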